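E is charged at 0.600 equiv, less than Z at 1.50 equiv, so I write the balance of E first.

| setting | Sunday's | Tuesday's | Friday's | ochre | grey | violet |
|---|---|---|---|---|---|---|
| J | 20 mM | 10 mM | 40 mM | 20 mM | 20 mM | 20 mM (fed, over 6.0 h) |
| Z | 1.5 equiv | 1.5 equiv | 1.5 equiv | 1.50 equiv | 1.50 equiv | 1.50 equiv |
| E | 0.60 equiv | 0.60 equiv | 0.60 equiv | 0.600 equiv | 0.600 equiv (fed, over 6.0 h) | 0.600 equiv |
| remark | run made earlier | run made earlier | run made earlier | everything together at the start | all else is in the flask from the start; the feed brings no volume worth counting | all else is in the flask from the start; the feed brings no volume worth counting |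
| time |  |  |  | 10 h | 10 h | 10 h |

| run | time / h | X / % | G / % |
|---|---|---|---|
| Sunday's | 0.833 | 0.3 | 1.6 |
| Sunday's | 2.00 | 0 | 3.1 |
| Sunday's | 4.00 | 0.2 | 5.7 |
| Sunday's | 10.0 | 0 | 10.4 |
| Tuesday's | 0.833 | 0.2 | 1.8 |
| Tuesday's | 2.00 | 0 | 3.5 |
| Tuesday's | 4.00 | 0.3 | 6.9 |
| Tuesday's | 10.0 | 0.8 | 13.0 |
| Friday's | 2.50 | 0.2 | 2.9 |
| Friday's | 5.00 | 0.2 | 5.4 |
| Friday's | 8.00 | 0.2 | 6.9 |
| Friday's | 10.0 | 0.7 | 7.6 |

(each reading ± 0.3 percentage points)



* which flask leads in share of X in X plus G ("all alike" within 1.5 percentage points) (ochre / grey / violet / all alike)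
* share of X in X plus G at the end, ochre
* share of X in X plus G at the end, grey
* share of X in X plus G at the end, violet

Does E fall away in ochre? Sunday's run is the same recipe, and its G of 10.4% at 10.0 h costs, at one E per G, 17.3% of the E charge. So cZ/cE goes from its charged 2.50 to about 3.02 by then.

I assume that X and G branch from one species, split by cZ/cE; the earlier runs all had the same charged ratio. The partition ratio σ (a selectivity factor), X found per G found in runs with this charged cZ/cE, is 0.0484, summed over the last readings. It is a reading, good to about a third. Ochre then has a share of 4.62%, and I take the same for violet, where Z and E both stand in the flask from the start.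

Which flask moves the ratio? Grey does. Its feed brings E 5.21 times as fast as Sunday's early G takes it, so I let cE follow what has been fed, and the share being formed at time t during the feed is σ/(σ + t/tf), with t/tf the part of E fed.

How much does that give? Averaged evenly over the feed, that share is 14.9%. Sunday's G, interpolated, puts 69.9% of the turnover before 6.0 h, so I expect 11.8% for grey, clear of the others by more than the margin.

The forecast says all alike, with ochre 4%, grey 3.5% and violet 3.5%, because “Nothing therefore supports a big selectivity switch from dosing”; on grey it stands below my figure.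

The flasks give ochre 5.06%, grey 12.1% and violet 5.13%, so grey leads.

    E + L → G (k = 3000 /M/h)
    J + X → Q (k = 7.40 /M/h)
    J ⇌ L (K = 0.100, k = 0.0240 /h)
    2 J → D (k = 6.20 /M/h)
    Z + L → X (k = 80.0 /M/h)

In grey, half of the turnover of the step from E and L to G up to 10 h is done by 3.90 h, earlier than the end of the feed at 6.0 h, while E is still going in. Carried to a further flask, like grey but with Z at 0.600 equiv, σ scales to 0.0194 and the same reckoning gives 5.95%; that flask gives 5.54%.

The numbers in the tables are simulated with constants of no real substance; scatter was added.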